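Positions are given in germacrane numbering (C1 to C15). Compound numbers are those of the steps and of the compound list.

## Analysis of the target

Target 32 is a ten-membered carbocycle (C1 to C10) in which an oxygen bridges C3 and C10. The atoms O, C3=C2, C1(=O) and C10 thus form a 3(2H)-furanone, whose 2,5-positions are spanned by the six-atom chain C4 to C9. C6 and C7 carry a trans-fused α-methylene-γ-butyrolactone (C11=C13, C12), C8 a methacrylate, and C4 an acetoxymethyl group on a Z C4=C5 olefin (C3 and C6 cis). There are four stereocenters: the contiguous triad C6 (R), C7 (R), C8 (S) and the quaternary C10 (R), which carries the methyl C14 and the ring oxygen. H6 and H7 are trans. In the zigzag C5 to C9 the C6 oxygen, C11 and the C8 oxygen lie on one side. The oxygen on C10 lies on the face of the large ring that holds the C6 and C8 oxygens, and C14 on the face of the C7–C11 bond. Sensitive groups are three Michael acceptors (methylene lactone, methacrylate, furanone–diene), the allylic acetate, the lactone and esters toward base, and the tertiary alkyl enol ether toward acid. The hard part is the oxygen-bearing quaternary C10 inside a strained bridged bicycle, set relative to a triad on the other side of a medium ring that also holds a Z-trisubstituted olefin. The route rests on one relation: the C3 oxygen is bonded to C10 and C1 carries oxygen, which is the pattern left when a C3 ketone oxygen opens a C1–C10 epoxide at C10.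

## Retrosynthetic reasoning

**End game (32 to 29).** The C15 acetate is taken back to alcohol 31 and silyl ether 30, and the C1 ketone to the allylic alcohol 29. The acetate is put on last because an allylic acetate on C4 would sit β to the carbon–metal bond of the ring closure and could be lost as an allene. The forward steps are an oxidation, a desilylation and an acetylation.

**O–C10 bond (29 to 27).** This is the strategic cut. It removes the five-membered oxygen ring and the C10 stereocenter together and leaves a ten-membered β,γ-epoxy enone, 27. No other cut of the furanone gives a precursor in which the ring itself holds nucleophile and electrophile in reach. The forward step has to deliver the C3 carbonyl oxygen to C10 with inversion and then lose a C2 proton.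

**C3–C4 bond (27 to 24).** The ketone is taken back to the carbinol 26 and the ring is opened between C3 and C4, giving a Z alkenyl iodide and an aldehyde in 24. This bond joins an sp2 carbon of fixed geometry to a carbonyl carbon, so the closure needs no stereocontrol, and the cis olefin and trans epoxide pre-fold the chain. The forward reaction must tolerate the epoxide, two acrylate units and a lactone.

**Epoxide C–O bonds (24 to 21).** The epoxide is taken back to the E olefin of the open-chain ester 21, not to a ring olefin. On the ring a reagent can reach only the outer face of the E olefin, and the ring conformer decides which epoxide results. Ten-membered lactones of this class usually hold the C10 methyl on the side of the C7–C11 bond, and that arrangement would give the (1R,10R)-epoxide, whose opening with inversion leads to the C10 epimer. On the open chain a chiral dioxirane decides the face, so the (1S,10S)-epoxide 22 is reached by reagent control. Ether cleavage and oxidation (23, 24) follow.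

**C7–C8 bond and ester (21 to 18 + 8).** The methacrylate is removed to alcohol 20, and C7–C8 is cut to give butenolide bromide 18 and aldehyde 8. This cut creates C7 and C8 together under control of the one stereocenter already present, C6, and forms the methylene lactone in the same step. The forward allylation has to add anti to the C6 substituent and through a closed transition state.

**Butenolide (18 to 15 + 16).** The C7=C11 bond is cut by metathesis, giving ester 17, which comes from dienol 15 and acid 16. This uses a commercial C4 acid for C11 to C13.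

**Iodo-dienol (15 to 9 + 10).** The C4–I bond comes from directed hydroalumination–iodination of enynol 13, which fixes the Z geometry through the C6 hydroxyl. C6 is set by kinetic resolution of racemic 12, made from acetylide 11 (from 9) and acrolein 10.

**Aldehyde 8 (8 to 1 + 2).** The chain is taken back through 7 and 6 to alcohol 5, in which the C10–C14 and C1–C2 bonds come from carboalumination of alkyne 1 and opening of oxirane 2. This gives the E trisubstituted olefin in one step and two chain ends that differ in their protecting groups.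

## Alternatives that were turned down

**Alternative 1:** The cut is C9–C10. In the forward direction fluoride frees a furan-3-olate whose methyl-bearing carbon attacks C9 of a terminal C8–C9 epoxide. This should give A1, the bicyclic furanone with a free C8 hydroxyl and the lactone carbons carried as two 4-methoxybenzyl ethers. In its favour, the furanone comes from a flat aromatic ring that survives many steps, C8 comes from a terminal epoxide of known configuration, and no β,γ-epoxy ketone is handled; on robustness of intermediates it is stronger than the chosen route. Against it, the furanolate is ambident (oxygen, the unsubstituted ring carbon, and the hindered substituted carbon that is needed). The closure must also span the 2,5-positions of a still planar furan with six atoms, and the C10 configuration rests only on a facial preference in that strained transition state. The lactone must then be unmasked and oxidised and the ester added, three to four further steps. The chosen route sets C10 by a stereospecific inversion of an epoxide whose configuration a reagent has fixed.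

**Alternative 2:** The ten-membered ring is not closed but released: the C1–C5 bond of a fused five–seven system is broken late. Ti(OiPr)4 binds a tertiary C1 alkoxide, the C1–C5 bond breaks as a spiro epoxide on C4 opens, and A2 should result, the ten-membered C1 ketone with C10 and C15 hydroxyls and silyl ethers at C3 and C8. The fragmentation is stereospecific, gives the Z olefin from the ring fusion, avoids a medium-ring closure, and carries C10 as a carbinol set on a rigid bicycle. On control of C10 and of the olefin geometry it is stronger than the chosen route. Against it, a hydroazulene with all stereocenters in matched relation has to be built in a long linear sequence. The methylene lactone would also face alkoxide conditions, and after the fragmentation five or more steps remain (C3 oxidation, cyclodehydration, acetylation, desilylation, esterification). The chosen route is convergent from two small fragments and reaches the furanone two steps after its precursor.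

**Alternative 3:** The cuts are C11–C12 and C12–O, so the methylene lactone is made last. A PdCl2/SnCl2/PPh3 cyclocarbonylation under CO joins the C6 hydroxyl, carbon monoxide and a C7 ethynyl group and should give A3, the target with a silyl ether in place of the methacrylate. It keeps the most electrophilic group out of the whole synthesis and leaves only two steps; on handling and on the length of the end game it is stronger. Against it, the allylic acetate on C15 is a substrate for zerovalent palladium, and the furanone would meet a Lewis acidic tin salt at elevated temperature. The plan also does nothing for the bridged furanone and C10, which would still need one of the other solutions upstream. The chosen route spends its key step on exactly that problem.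

Key step: step 17

Remark on the chemistry (assumption): on the closed ring the reachable face of the E C1=C10 olefin is taken to be the one that leads to the (1R,10R)-epoxide; the epoxide is therefore set on the open chain in step 12.
Remark: silyl ethers 1 and 9 and the L-fructose-derived Shi ketone are taken as purchased.

## Steps

Step 1
Reactants: 1 (but-3-yn-1-yloxy)(tert-butyl)dimethylsilane; 2 oxirane (ethylene oxide)
Product: 5 (3E)-6-(tert-butyldimethylsilyloxy)-4-methylhex-3-en-1-ol, via alkenyldimethylalane 3 (not isolated), via lithium alkenylalanate 4 (not isolated)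
Conditions: AlMe3, Cp2ZrCl2 (0.25 equiv), CH2Cl2, 0 °C to rt; excess AlMe3 removed in vacuo; n-BuLi, THF/hexane, −78 °C; then 2, −78 °C to rt; aq. work-up
Reagents that add atoms: trimethylaluminium, C[Al](C)C
Why: Negishi zirconium-catalysed carboalumination adds methyl and aluminium syn across the terminal alkyne with methyl on the inner carbon, which fixes C14 and the E geometry of C1=C10; the lithium alanate then opens ethylene oxide with retention at the alkenyl carbon.

Step 2
Reactants: 5 (3E)-6-(tert-butyldimethylsilyloxy)-4-methylhex-3-en-1-ol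
Product: 6 tert-butyl{[(3E)-6-(4-methoxybenzyloxy)-3-methylhex-3-en-1-yl]oxy}dimethylsilane
Conditions: NaH, 4-methoxybenzyl chloride, Bu4NI (cat.), THF/DMF, 0 °C to rt
Reagents that add atoms: 4-methoxybenzyl chloride, COc1ccc(CCl)cc1
Why: Williamson etherification of the primary alkoxide; the primary silyl ether is stable to NaH, so the two chain ends become distinguishable.

Step 3
Reactants: 6 tert-butyl{[(3E)-6-(4-methoxybenzyloxy)-3-methylhex-3-en-1-yl]oxy}dimethylsilane
Product: 7 (3E)-6-(4-methoxybenzyloxy)-3-methylhex-3-en-1-ol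
Conditions: Bu4NF, THF, 0 °C to rt
Reagents that add atoms: none
Why: Fluoride-mediated desilylation frees the C8 hydroxyl while the benzylic ether at C3 stays.

Step 4
Reactants: 7 (3E)-6-(4-methoxybenzyloxy)-3-methylhex-3-en-1-ol
Product: 8 (3E)-6-(4-methoxybenzyloxy)-3-methylhex-3-enal
Conditions: Dess–Martin periodinane, pyridine, CH2Cl2, 0 °C; used at once
Reagents that add atoms: none
Why: Dess–Martin oxidation under buffered, non-basic conditions should give the β,γ-unsaturated aldehyde without migration of the olefin into conjugation.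

Step 5
Reactants: 9 tert-butyldimethyl(prop-2-yn-1-yloxy)silane; 10 prop-2-enal (acrolein)
Product: 12 rac-6-(tert-butyldimethylsilyloxy)hex-1-en-4-yn-3-ol, via lithium acetylide 11 (not isolated)
Conditions: n-BuLi, THF, −78 °C; then 10, −78 °C; H2O
Reagents that add atoms: none
Why: 1,2-Addition of a lithium acetylide to acrolein at low temperature forms C5–C6; the carbinol center is not controlled here.

Step 6
Reactants: 12 rac-6-(tert-butyldimethylsilyloxy)hex-1-en-4-yn-3-ol
Product: 13 (3S)-6-(tert-butyldimethylsilyloxy)hex-1-en-4-yn-3-ol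
Conditions: Ti(OiPr)4 (0.15 equiv), L-(+)-diisopropyl tartrate (0.2 equiv), t-BuOOH (0.6 equiv), 4 Å MS, CH2Cl2, −20 °C
Reagents that add atoms: none
Why: Sharpless kinetic resolution of a secondary allylic alcohol: with the L-(+)-tartrate the (R)-enantiomer should be epoxidised fast at its vinyl group, so the slow (S)-enantiomer is recovered and sets C6; at most half of the racemate is used.

Step 7
Reactants: 13 (3S)-6-(tert-butyldimethylsilyloxy)hex-1-en-4-yn-3-ol
Product: 15 (3S,4Z)-6-(tert-butyldimethylsilyloxy)-5-iodohexa-1,4-dien-3-ol, via sodium alkenylalanate 14 (not isolated)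
Conditions: NaAlH2(OCH2CH2OMe)2, THF, 0 °C; then I2, THF, −78 °C
Reagents that add atoms: iodine, II
Why: Alkoxide-directed trans-hydroalumination of the propargylic alcohol delivers hydride to C5 and aluminium to C4 within a five-membered alanate, and iodinolysis with retention gives the Z iodide (iodine cis to the carbinol carbon). The temperature is kept low so that the alanate does not eliminate the neighbouring silyloxy group to an allene.

Step 8
Reactants: 15 (3S,4Z)-6-(tert-butyldimethylsilyloxy)-5-iodohexa-1,4-dien-3-ol; 16 2-(bromomethyl)prop-2-enoic acid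
Product: 17 (3S,4Z)-6-(tert-butyldimethylsilyloxy)-5-iodohexa-1,4-dien-3-yl 2-(bromomethyl)prop-2-enoate
Conditions: DCC, DMAP (5 mol%), CH2Cl2, −10 to 0 °C
Reagents that add atoms: none
Why: Steglich esterification; DMAP is kept catalytic and cold because it can also displace the allylic bromide.

Step 9
Reactants: 17 (3S,4Z)-6-(tert-butyldimethylsilyloxy)-5-iodohexa-1,4-dien-3-yl 2-(bromomethyl)prop-2-enoate
Product: 18 (5S)-3-(bromomethyl)-5-[(1Z)-3-(tert-butyldimethylsilyloxy)-2-iodoprop-1-en-1-yl]furan-2(5H)-one
Conditions: second-generation Grubbs catalyst (5 mol%), toluene, 80 °C, 0.01 M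
Reagents that add atoms: none
Why: Ring-closing metathesis of an acrylate-type ester of an allylic alcohol to a butenolide: the terminal vinyl group loads the catalyst and closes on the 1,1-disubstituted acrylate olefin with loss of ethylene. The iodo-olefin is too hindered and electron-poor to take part.

Step 10
Reactants: 18 (5S)-3-(bromomethyl)-5-[(1Z)-3-(tert-butyldimethylsilyloxy)-2-iodoprop-1-en-1-yl]furan-2(5H)-one; 8 (3E)-6-(4-methoxybenzyloxy)-3-methylhex-3-enal
Product: 20 (4R,5S)-5-[(1Z)-3-(tert-butyldimethylsilyloxy)-2-iodoprop-1-en-1-yl]-4-[(1S,3E)-1-hydroxy-6-(4-methoxybenzyloxy)-3-methylhex-3-en-1-yl]-3-methylidenedihydrofuran-2(3H)-one, via allylzinc bromide 19 (not isolated)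
Conditions: Zn dust, THF/sat. aq. NH4Cl, 0 °C to rt
Reagents that add atoms: none
Why: Barbier allylation: zinc inserts into the allylic bromide and the allylzinc adds through its ring carbon (SE2') in a chair-like six-membered transition state, which forms C7–C8 and the exo-methylene lactone. C7 is set trans to the C6 substituent because the aldehyde approaches the butenolide face away from the alkenyl group. C8 is set by the fixed geometry of the ring-bound allyl unit (C6 trans to the zinc-bearing carbon, E-crotyl type), which gives the anti adduct, (7R,8S) in germacrane numbering.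

Step 11
Reactants: 20 (4R,5S)-5-[(1Z)-3-(tert-butyldimethylsilyloxy)-2-iodoprop-1-en-1-yl]-4-[(1S,3E)-1-hydroxy-6-(4-methoxybenzyloxy)-3-methylhex-3-en-1-yl]-3-methylidenedihydrofuran-2(3H)-one
Product: 21 (1S,3E)-1-[(2S,3R)-2-[(1Z)-3-(tert-butyldimethylsilyloxy)-2-iodoprop-1-en-1-yl]-4-methylidene-5-oxooxolan-3-yl]-6-(4-methoxybenzyloxy)-3-methylhex-3-en-1-yl 2-methylprop-2-enoate
Conditions: methacrylic anhydride, Et3N, DMAP (cat.), CH2Cl2, 0 °C to rt
Reagents that add atoms: methacrylic anhydride, C=C(C)C(=O)OC(=O)C(C)=C
Why: DMAP-catalysed acylation of the secondary alcohol; the final ester is installed here so that no free C8 hydroxyl is left that could attack the lactone.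

Step 12
Reactants: 21 (1S,3E)-1-[(2S,3R)-2-[(1Z)-3-(tert-butyldimethylsilyloxy)-2-iodoprop-1-en-1-yl]-4-methylidene-5-oxooxolan-3-yl]-6-(4-methoxybenzyloxy)-3-methylhex-3-en-1-yl 2-methylprop-2-enoate
Product: 22 (1S)-1-[(2S,3R)-2-[(1Z)-3-(tert-butyldimethylsilyloxy)-2-iodoprop-1-en-1-yl]-4-methylidene-5-oxooxolan-3-yl]-2-[(2S,3S)-3-[2-(4-methoxybenzyloxy)ethyl]-2-methyloxiran-2-yl]ethyl 2-methylprop-2-enoate (the (1S,10S)-epoxide)
Conditions: L-fructose-derived Shi ketone (0.3 equiv), KHSO5 (Oxone), K2CO3, Bu4NHSO4 (cat.), MeCN/CH2(OMe)2/aq. Na2B4O7 buffer (pH 10.5), 0 °C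
Reagents that add atoms: potassium peroxymonosulfate (KHSO5), [K+].[O-]S(=O)(=O)OO
Why: Shi epoxidation: the chiral dioxirane epoxidises the only electron-rich olefin through a spiro transition state. The D-fructose-derived ketone is known to give (R,R)-epoxides from E olefins of this substitution pattern, so its enantiomer should give the (1S,10S)-epoxide whatever the remote stereocenters are. The acrylate olefins and the iodo-olefin are electron-poor and should stay untouched.

Step 13
Reactants: 22 the (1S,10S)-epoxide with a 4-methoxybenzyl ether at C3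
Product: 23 (1S)-2-[(2S,3S)-3-(2-hydroxyethyl)-2-methyloxiran-2-yl]-1-[(2S,3R)-2-[(1Z)-3-(tert-butyldimethylsilyloxy)-2-iodoprop-1-en-1-yl]-4-methylidene-5-oxooxolan-3-yl]ethyl 2-methylprop-2-enoate
Conditions: DDQ, CH2Cl2/pH 7 buffer, 0 °C
Reagents that add atoms: none
Why: Oxidative cleavage of the 4-methoxybenzyl ether by DDQ in wet buffered medium; epoxide, silyl ether, iodide and esters are inert to it.

Step 14
Reactants: 23 the C3 primary alcohol
Product: 24 (1S)-2-[(2S,3S)-2-methyl-3-(2-oxoethyl)oxiran-2-yl]-1-[(2S,3R)-2-[(1Z)-3-(tert-butyldimethylsilyloxy)-2-iodoprop-1-en-1-yl]-4-methylidene-5-oxooxolan-3-yl]ethyl 2-methylprop-2-enoate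
Conditions: Dess–Martin periodinane, pyridine, CH2Cl2, 0 °C; no chromatography, used at once
Reagents that add atoms: none
Why: Dess–Martin oxidation; the β,γ-epoxy aldehyde can lose its α-proton with opening of the epoxide, so it is kept cold and carried on directly.

Step 15
Reactants: 24 the β,γ-epoxy aldehyde with the Z alkenyl iodide
Product: 26 (1S,6R,7R,8S,10S)-15-(tert-butyldimethylsilyloxy)-1,10-epoxy-3-hydroxy-8-(methacryloyloxy)germacra-4Z,11(13)-dien-12,6-olide (C3 epimers), via alkenylchromium dichloride 25 (not isolated)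
Conditions: CrCl2 (10 equiv), NiCl2 (cat.), DMSO, rt, 0.002 M, slow addition
Reagents that add atoms: none
Why: Nozaki–Hiyama–Kishi reaction: zerovalent nickel inserts into the C–I bond and transmetalation to trivalent chromium gives an alkenylchromium that adds only to the aldehyde, closing C3–C4 with retention of the Z geometry. The cis olefin and trans epoxide pre-fold the chain and high dilution favours ring closure. C3 is not controlled because it is oxidised in the next step.

Step 16
Reactants: 26 the macrocyclic epoxy allylic alcohol (C3 epimers)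
Product: 27 (1S,6R,7R,8S,10S)-15-(tert-butyldimethylsilyloxy)-1,10-epoxy-8-(methacryloyloxy)-3-oxogermacra-4Z,11(13)-dien-12,6-olide
Conditions: Dess–Martin periodinane, pyridine, CH2Cl2, 0 °C
Reagents that add atoms: none
Why: Dess–Martin oxidation of the allylic alcohol should give the enone from both epimers; buffering avoids acid-triggered opening of the epoxide and base-triggered elimination of the β,γ-epoxy ketone.

Step 17
Reactants: 27 (1S,6R,7R,8S,10S)-15-(tert-butyldimethylsilyloxy)-1,10-epoxy-8-(methacryloyloxy)-3-oxogermacra-4Z,11(13)-dien-12,6-olide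
Product: 29 (1S,6R,7R,8S,10R)-15-(tert-butyldimethylsilyloxy)-3,10-epoxy-1-hydroxy-8-(methacryloyloxy)germacra-2,4Z,11(13)-trien-12,6-olide, via oxocarbenium borate 28 (not isolated)
Conditions: BF3·OEt2 (0.3 equiv), CH2Cl2, −78 to −40 °C; Et3N quench
Reagents that add atoms: none
Why: BF3 binds the epoxide oxygen and weakens the tertiary C10–O bond. The C3 carbonyl oxygen, held over the inner side of C10 because C2 links C1 and C3, attacks C10 anti to the departing oxygen and gives an oxocarbenium borate. Loss of a C2 proton to the borate alkoxide then gives the enol ether and the C1 alcohol and frees BF3. The closest known reaction type is the acid-mediated cyclisation of β,γ-epoxy ketones to furans through 3-hydroxy-2,3-dihydrofurans; here quaternary C10 stops the sequence at the hydroxy dihydrofuran. The five-membered ring closes in a 5-endo epoxide opening, the 4-exo mode at C1 giving an oxetane being out of reach. C10 is formed with inversion, so the (10S) epoxide carbon set in step 12 becomes (10R), while C1 keeps its oxygen and configuration. The step needs oxygen to attack instead of carbon (C4=C5 is an electron-poor enone olefin and offers no π-nucleophile) and C10 to be attacked instead of C1 (ring size and the tertiary center). It also needs closure to outrun loss of a C9 or C14 proton and a 1,2-hydride shift, which the low temperature and the proximity of the carbonyl should secure. A short contact time and the basic quench protect the allylic C1 alcohol of the product against ionisation.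

Step 18
Reactants: 29 the C1 alcohol
Product: 30 (6R,7R,8S,10R)-15-(tert-butyldimethylsilyloxy)-3,10-epoxy-8-(methacryloyloxy)-1-oxogermacra-2,4Z,11(13)-trien-12,6-olide
Conditions: Dess–Martin periodinane, pyridine, CH2Cl2, 0 °C to rt
Reagents that add atoms: none
Why: Dess–Martin oxidation of the secondary allylic alcohol to the 3(2H)-furanone; C10 is quaternary, so enolisation cannot touch it.

Step 19
Reactants: 30 the furanone silyl ether
Product: 31 (6R,7R,8S,10R)-3,10-epoxy-15-hydroxy-8-(methacryloyloxy)-1-oxogermacra-2,4Z,11(13)-trien-12,6-olide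
Conditions: HF·pyridine, pyridine/THF, 0 °C to rt
Reagents that add atoms: none
Why: Fluoride cleavage of the primary allylic silyl ether under weakly acidic, non-basic conditions that the furanone, lactone and esters should tolerate.

Step 20
Reactants: 31 the C15 alcohol
Product: 32 (6R,7R,8S,10R)-15-acetoxy-3,10-epoxy-8-(methacryloyloxy)-1-oxogermacra-2,4Z,11(13)-trien-12,6-olide (target)
Conditions: Ac2O, pyridine, DMAP (cat.), CH2Cl2, 0 °C
Reagents that add atoms: acetic anhydride, CC(=O)OC(C)=O
Why: Acetylation of the primary allylic alcohol, the only hydroxyl left.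

## Compound list

1 | (but-3-yn-1-yloxy)(tert-butyl)dimethylsilane | C#CCCO[Si](C)(C)C(C)(C)C | starting material
2 | oxirane (ethylene oxide) | C1CO1 | starting material
3 | [(1E)-4-(tert-butyldimethylsilyloxy)-2-methylbut-1-en-1-yl]dimethylalane | C[Al](C)/C=C(\C)CCO[Si](C)(C)C(C)(C)C | intermediate (not isolated)
4 | lithium butyl[(1E)-4-(tert-butyldimethylsilyloxy)-2-methylbut-1-en-1-yl]dimethylalanate | [Li+].CCCC[Al-](C)(C)/C=C(\C)CCO[Si](C)(C)C(C)(C)C | intermediate (not isolated)
5 | (3E)-6-(tert-butyldimethylsilyloxy)-4-methylhex-3-en-1-ol | OCC/C=C(\C)CCO[Si](C)(C)C(C)(C)C | intermediate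
6 | tert-butyl{[(3E)-6-(4-methoxybenzyloxy)-3-methylhex-3-en-1-yl]oxy}dimethylsilane | COc1ccc(COCC/C=C(\C)CCO[Si](C)(C)C(C)(C)C)cc1 | intermediate
7 | (3E)-6-(4-methoxybenzyloxy)-3-methylhex-3-en-1-ol | COc1ccc(COCC/C=C(\C)CCO)cc1 | intermediate
8 | (3E)-6-(4-methoxybenzyloxy)-3-methylhex-3-enal | COc1ccc(COCC/C=C(\C)CC=O)cc1 | intermediate
9 | tert-butyldimethyl(prop-2-yn-1-yloxy)silane | C#CCO[Si](C)(C)C(C)(C)C | starting material
10 | prop-2-enal (acrolein) | C=CC=O | starting material
11 | lithium 3-(tert-butyldimethylsilyloxy)prop-1-yn-1-ide | [Li]C#CCO[Si](C)(C)C(C)(C)C | intermediate (not isolated)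
12 | rac-6-(tert-butyldimethylsilyloxy)hex-1-en-4-yn-3-ol | C=CC(O)C#CCO[Si](C)(C)C(C)(C)C | intermediate
13 | (3S)-6-(tert-butyldimethylsilyloxy)hex-1-en-4-yn-3-ol | C=C[C@H](O)C#CCO[Si](C)(C)C(C)(C)C | intermediate
14 | sodium (5S)-3-[(tert-butyldimethylsilyloxy)methyl]-5-ethenyl-2,2-bis(2-methoxyethoxy)-2,5-dihydro-1,2-oxaluminol-2-uide | [Na+].COCCO[Al-]1(OCCOC)O[C@@H](C=C)C=C1CO[Si](C)(C)C(C)(C)C | intermediate (not isolated)
15 | (3S,4Z)-6-(tert-butyldimethylsilyloxy)-5-iodohexa-1,4-dien-3-ol | C=C[C@H](O)/C=C(\I)CO[Si](C)(C)C(C)(C)C | intermediate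
16 | 2-(bromomethyl)prop-2-enoic acid | C=C(CBr)C(=O)O | starting material
17 | (3S,4Z)-6-(tert-butyldimethylsilyloxy)-5-iodohexa-1,4-dien-3-yl 2-(bromomethyl)prop-2-enoate | C=C[C@H](OC(=O)C(=C)CBr)/C=C(\I)CO[Si](C)(C)C(C)(C)C | intermediate
18 | (5S)-3-(bromomethyl)-5-[(1Z)-3-(tert-butyldimethylsilyloxy)-2-iodoprop-1-en-1-yl]furan-2(5H)-one | BrCC1=C[C@@H](/C=C(\I)CO[Si](C)(C)C(C)(C)C)OC1=O | intermediate
19 | bromo{[(5S)-5-[(1Z)-3-(tert-butyldimethylsilyloxy)-2-iodoprop-1-en-1-yl]-2-oxo-2,5-dihydrofuran-3-yl]methyl}zinc | Br[Zn]CC1=C[C@@H](/C=C(\I)CO[Si](C)(C)C(C)(C)C)OC1=O | intermediate (not isolated)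
20 | (4R,5S)-5-[(1Z)-3-(tert-butyldimethylsilyloxy)-2-iodoprop-1-en-1-yl]-4-[(1S,3E)-1-hydroxy-6-(4-methoxybenzyloxy)-3-methylhex-3-en-1-yl]-3-methylidenedihydrofuran-2(3H)-one | COc1ccc(COCC/C=C(\C)C[C@H](O)[C@H]2C(=C)C(=O)O[C@@H]2/C=C(\I)CO[Si](C)(C)C(C)(C)C)cc1 | intermediate
21 | (1S,3E)-1-[(2S,3R)-2-[(1Z)-3-(tert-butyldimethylsilyloxy)-2-iodoprop-1-en-1-yl]-4-methylidene-5-oxooxolan-3-yl]-6-(4-methoxybenzyloxy)-3-methylhex-3-en-1-yl 2-methylprop-2-enoate | COc1ccc(COCC/C=C(\C)C[C@H](OC(=O)C(C)=C)[C@H]2C(=C)C(=O)O[C@@H]2/C=C(\I)CO[Si](C)(C)C(C)(C)C)cc1 | intermediate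
22 | (1S)-1-[(2S,3R)-2-[(1Z)-3-(tert-butyldimethylsilyloxy)-2-iodoprop-1-en-1-yl]-4-methylidene-5-oxooxolan-3-yl]-2-[(2S,3S)-3-[2-(4-methoxybenzyloxy)ethyl]-2-methyloxiran-2-yl]ethyl 2-methylprop-2-enoate | COc1ccc(COCC[C@@H]3O[C@@]3(C)C[C@H](OC(=O)C(C)=C)[C@H]2C(=C)C(=O)O[C@@H]2/C=C(\I)CO[Si](C)(C)C(C)(C)C)cc1 | intermediate
23 | (1S)-2-[(2S,3S)-3-(2-hydroxyethyl)-2-methyloxiran-2-yl]-1-[(2S,3R)-2-[(1Z)-3-(tert-butyldimethylsilyloxy)-2-iodoprop-1-en-1-yl]-4-methylidene-5-oxooxolan-3-yl]ethyl 2-methylprop-2-enoate | OCC[C@@H]1O[C@@]1(C)C[C@H](OC(=O)C(C)=C)[C@H]2C(=C)C(=O)O[C@@H]2/C=C(\I)CO[Si](C)(C)C(C)(C)C | intermediate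
24 | (1S)-2-[(2S,3S)-2-methyl-3-(2-oxoethyl)oxiran-2-yl]-1-[(2S,3R)-2-[(1Z)-3-(tert-butyldimethylsilyloxy)-2-iodoprop-1-en-1-yl]-4-methylidene-5-oxooxolan-3-yl]ethyl 2-methylprop-2-enoate | O=CC[C@@H]1O[C@@]1(C)C[C@H](OC(=O)C(C)=C)[C@H]2C(=C)C(=O)O[C@@H]2/C=C(\I)CO[Si](C)(C)C(C)(C)C | intermediate
25 | alkenylchromium dichloride derived from 24 (CrCl2 group in place of iodine, Z geometry kept) | O=CC[C@@H]1O[C@@]1(C)C[C@H](OC(=O)C(C)=C)[C@H]2C(=C)C(=O)O[C@@H]2/C=C(/CO[Si](C)(C)C(C)(C)C)[Cr](Cl)Cl | intermediate (not isolated)
26 | (1S,6R,7R,8S,10S)-15-(tert-butyldimethylsilyloxy)-1,10-epoxy-3-hydroxy-8-(methacryloyloxy)germacra-4Z,11(13)-dien-12,6-olide (C3 epimers) | C=C(C)C(=O)O[C@H]1C[C@]3(C)O[C@H]3CC(O)/C(CO[Si](C)(C)C(C)(C)C)=C\[C@H]2OC(=O)C(=C)[C@H]12 | intermediate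
27 | (1S,6R,7R,8S,10S)-15-(tert-butyldimethylsilyloxy)-1,10-epoxy-8-(methacryloyloxy)-3-oxogermacra-4Z,11(13)-dien-12,6-olide | C=C(C)C(=O)O[C@H]1C[C@]3(C)O[C@H]3CC(=O)/C(CO[Si](C)(C)C(C)(C)C)=C\[C@H]2OC(=O)C(=C)[C@H]12 | intermediate
28 | bicyclic oxocarbenium ion (O bonded to C10, O=C3 positively charged) with the C1 oxygen bound to BF3 | C=C(C)C(=O)O[C@H]1C[C@@]2(C)[O+]=C(C[C@@H]2O[B-](F)(F)F)/C(CO[Si](C)(C)C(C)(C)C)=C\[C@H]2OC(=O)C(=C)[C@H]12 | intermediate (not isolated)
29 | (1S,6R,7R,8S,10R)-15-(tert-butyldimethylsilyloxy)-3,10-epoxy-1-hydroxy-8-(methacryloyloxy)germacra-2,4Z,11(13)-trien-12,6-olide | C=C(C)C(=O)O[C@H]1C[C@@]2(C)OC(=C[C@@H]2O)/C(CO[Si](C)(C)C(C)(C)C)=C\[C@H]2OC(=O)C(=C)[C@H]12 | intermediate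
30 | (6R,7R,8S,10R)-15-(tert-butyldimethylsilyloxy)-3,10-epoxy-8-(methacryloyloxy)-1-oxogermacra-2,4Z,11(13)-trien-12,6-olide | C=C(C)C(=O)O[C@H]1C[C@@]2(C)OC(=CC2=O)/C(CO[Si](C)(C)C(C)(C)C)=C\[C@H]2OC(=O)C(=C)[C@H]12 | intermediate
31 | (6R,7R,8S,10R)-3,10-epoxy-15-hydroxy-8-(methacryloyloxy)-1-oxogermacra-2,4Z,11(13)-trien-12,6-olide | C=C(C)C(=O)O[C@H]1C[C@@]2(C)OC(=CC2=O)/C(CO)=C\[C@H]2OC(=O)C(=C)[C@H]12 | intermediate
32 | (6R,7R,8S,10R)-15-acetoxy-3,10-epoxy-8-(methacryloyloxy)-1-oxogermacra-2,4Z,11(13)-trien-12,6-olide | C=C(C)C(=O)O[C@H]1C[C@@]2(C)OC(=CC2=O)/C(COC(C)=O)=C\[C@H]2OC(=O)C(=C)[C@H]12 | target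

## Step count and least certain steps

Total: 20 steps. Longest linear sequence: 16 steps (9 to 32 through steps 5 to 20); the branch from 1 (steps 1 to 4) joins at step 10.

**Step 17 (key step).** Most likely to go wrong:
- E1-type collapse of the BF3-bound epoxide (loss of a C9 or C14 proton to an allylic alcohol, or a 1,2-hydride shift to a C1 ketone) before the carbonyl oxygen closes;
- enolisation toward C2 with opening of the epoxide from the other side;
- ionisation of the allylic, enol-ether-stabilised C1 alcohol of the product on long contact with the Lewis acid.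

Fallback: it sets out from 27 and comes back at 32. Dilute aqueous HClO4 in THF should open the epoxide at the tertiary carbon with water, with inversion at C10 whether or not the ketone assists, and remove the silyl ether. This gives (1S,6R,7R,8S,10R)-1,10,15-trihydroxy-8-(methacryloyloxy)-3-oxogermacra-4Z,11(13)-dien-12,6-olide F1, which may sit as its C3 hemiketal. Acetyl chloride and 2,4,6-collidine at −78 °C should acetylate only the primary allylic hydroxyl to the 15-acetate F2. Dess–Martin oxidation of the secondary C1 hydroxyl gives the 10-hydroxy-1,3-diketone F3. Catalytic TsOH then closes and dehydrates it to the 3(2H)-furanone, the classical furanone synthesis from α'-hydroxy-1,3-diketones, which is 32.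

**Step 15.** Most likely to go wrong: elimination of the β,γ-epoxy aldehyde to a γ-hydroxy enal, or opening of the epoxide by chromium salts, during a slow, dilute ring closure.

Fallback: it sets out from 21 and comes back at 30. The olefin is kept until the ring is closed and C10 is then oxygenated with retention instead of inversion.
- DDQ on 21 gives the alcohol F4, the C3 primary alcohol with the E olefin intact.
- Dess–Martin oxidation gives the β,γ-unsaturated aldehyde F5.
- CrCl2/NiCl2 ring closure gives the macrocyclic dienol F6.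
- Dess–Martin oxidation gives the trienone F7.
- OsO4 (cat.) with N-methylmorpholine N-oxide should dihydroxylate the only electron-rich olefin from its outer face to the (1R,10R)-diol F8. The face that was unsuitable for an epoxide to be opened with inversion is the right one here, because the C10–O bond is kept.
- Dess–Martin oxidation of the secondary hydroxyl gives the 10-hydroxy-1,3-diketone F9.
- Pyridinium tosylate closes and dehydrates it to 30.

**Step 12.** Most likely to go wrong: oxidation at the alkenyl iodide by the dioxirane, or damage to the methylene lactone and the methacrylate in the basic aqueous medium.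

Fallback: the detour of step 15, which leaves the main line at 21, never makes 22 and comes back at 30. It adds no compound beyond F4 to F9 (F0).

**Step 10.** Most likely to go wrong: loss of simple diastereoselectivity at C8 if an open or boat-like transition state competes in the aqueous medium, and, less likely, attack on the face of the C6 substituent.

Fallback: it sets out from 18 and 8 and comes back at 21. The C8-epimeric alcohol F10 is separated and esterified with methacrylic acid under Mitsunobu conditions (PPh3, diisopropyl azodicarboxylate, THF, 0 °C), which inverts C8 and installs the ester in one operation.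

## Further compounds

F1 | step 17 | (1S,6R,7R,8S,10R)-1,10,15-trihydroxy-8-(methacryloyloxy)-3-oxogermacra-4Z,11(13)-dien-12,6-olide | C=C(C)C(=O)O[C@H]1C[C@@](C)(O)[C@@H](O)CC(=O)/C(CO)=C\[C@H]2OC(=O)C(=C)[C@H]12
F2 | step 17 | (1S,6R,7R,8S,10R)-15-acetoxy-1,10-dihydroxy-8-(methacryloyloxy)-3-oxogermacra-4Z,11(13)-dien-12,6-olide | C=C(C)C(=O)O[C@H]1C[C@@](C)(O)[C@@H](O)CC(=O)/C(COC(C)=O)=C\[C@H]2OC(=O)C(=C)[C@H]12
F3 | step 17 | (6R,7R,8S,10R)-15-acetoxy-10-hydroxy-8-(methacryloyloxy)-1,3-dioxogermacra-4Z,11(13)-dien-12,6-olide | C=C(C)C(=O)O[C@H]1C[C@@](C)(O)C(=O)CC(=O)/C(COC(C)=O)=C\[C@H]2OC(=O)C(=C)[C@H]12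
F4 | step 15 | (1S,3E)-1-[(2S,3R)-2-[(1Z)-3-(tert-butyldimethylsilyloxy)-2-iodoprop-1-en-1-yl]-4-methylidene-5-oxooxolan-3-yl]-6-hydroxy-3-methylhex-3-en-1-yl 2-methylprop-2-enoate | OCC/C=C(\C)C[C@H](OC(=O)C(C)=C)[C@H]1C(=C)C(=O)O[C@@H]1/C=C(\I)CO[Si](C)(C)C(C)(C)C
F5 | step 15 | (1S,3E)-1-[(2S,3R)-2-[(1Z)-3-(tert-butyldimethylsilyloxy)-2-iodoprop-1-en-1-yl]-4-methylidene-5-oxooxolan-3-yl]-3-methyl-6-oxohex-3-en-1-yl 2-methylprop-2-enoate | O=CC/C=C(\C)C[C@H](OC(=O)C(C)=C)[C@H]1C(=C)C(=O)O[C@@H]1/C=C(\I)CO[Si](C)(C)C(C)(C)C
F6 | step 15 | (6R,7R,8S)-15-(tert-butyldimethylsilyloxy)-3-hydroxy-8-(methacryloyloxy)germacra-1(10)E,4Z,11(13)-trien-12,6-olide (C3 epimers) | C=C(C)C(=O)O[C@H]1C/C(C)=C/CC(O)/C(CO[Si](C)(C)C(C)(C)C)=C\[C@H]2OC(=O)C(=C)[C@H]12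
F7 | step 15 | (6R,7R,8S)-15-(tert-butyldimethylsilyloxy)-8-(methacryloyloxy)-3-oxogermacra-1(10)E,4Z,11(13)-trien-12,6-olide | C=C(C)C(=O)O[C@H]1C/C(C)=C/CC(=O)/C(CO[Si](C)(C)C(C)(C)C)=C\[C@H]2OC(=O)C(=C)[C@H]12
F8 | step 15 | (1R,6R,7R,8S,10R)-15-(tert-butyldimethylsilyloxy)-1,10-dihydroxy-8-(methacryloyloxy)-3-oxogermacra-4Z,11(13)-dien-12,6-olide | C=C(C)C(=O)O[C@H]1C[C@@](C)(O)[C@H](O)CC(=O)/C(CO[Si](C)(C)C(C)(C)C)=C\[C@H]2OC(=O)C(=C)[C@H]12
F9 | step 15 | (6R,7R,8S,10R)-15-(tert-butyldimethylsilyloxy)-10-hydroxy-8-(methacryloyloxy)-1,3-dioxogermacra-4Z,11(13)-dien-12,6-olide | C=C(C)C(=O)O[C@H]1C[C@@](C)(O)C(=O)CC(=O)/C(CO[Si](C)(C)C(C)(C)C)=C\[C@H]2OC(=O)C(=C)[C@H]12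
F0 | step 12 | none | none
F10 | step 10 | (4R,5S)-5-[(1Z)-3-(tert-butyldimethylsilyloxy)-2-iodoprop-1-en-1-yl]-4-[(1R,3E)-1-hydroxy-6-(4-methoxybenzyloxy)-3-methylhex-3-en-1-yl]-3-methylidenedihydrofuran-2(3H)-one | COc1ccc(COCC/C=C(\C)C[C@@H](O)[C@H]2C(=C)C(=O)O[C@@H]2/C=C(\I)CO[Si](C)(C)C(C)(C)C)cc1
A1 | alternative 1 | bicyclic furanone with free C8 hydroxyl and the lactone carbons as two 4-methoxybenzyl ethers | O[C@H]1C[C@@]2(C)OC(=CC2=O)/C(COC(C)=O)=C\[C@@H](OCc3ccc(OC)cc3)[C@@H]1C(=C)COCc1ccc(OC)cc1
A2 | alternative 2 | ten-membered C1 ketone with C10 and C15 hydroxyls, C3 triethylsilyl ether and C8 tert-butyldimethylsilyl ether | CC(C)(C)[Si](C)(C)O[C@H]1C[C@@](C)(O)C(=O)C[C@@H](O[Si](CC)(CC)CC)/C(CO)=C\[C@H]2OC(=O)C(=C)[C@H]12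
A3 | alternative 3 | target with a tert-butyldimethylsilyl ether at C8 in place of the methacrylate | CC(C)(C)[Si](C)(C)O[C@H]1C[C@@]2(C)OC(=CC2=O)/C(COC(C)=O)=C\[C@H]2OC(=O)C(=C)[C@H]12
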